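At 2.00 h the spring run reads 8.5% of E and the midnight run 3.0%, so the hotter run reads higher, and I work from that gap.

| flask | L | X | temperature | remark | time |
|---|---|---|---|---|---|
| midnight | 0.10 M | 0.042 M | 88 °C | run made earlier |  |
| spring | 0.10 M | 0.066 M | 104 °C | run made earlier |  |
| elm | 0.10 M | 0.0300 M | 95 °C |  | 5.0 h |
| maple | 0.10 M | 0.0300 M |  | at 80 °C until 1.0 h, from then on at 110 °C | 5.0 h |
| oak | 0.10 M | 0.0300 M | 80 °C |  | 5.0 h |
| alder | 0.10 M | 0.0300 M | 110 °C |  | 5.0 h |

- midnight (time / h: E / %): 0.333: 0; 1.00: 1.1; 2.00: 3.0; 2.50: 2.6; 4.00: 3.5; 5.00: 4.3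
- spring (time / h: E / %): 0.250: 3.0; 0.417: 3.3; 0.667: 3.5; 1.33: 6.6; 2.00: 8.5; 3.00: 9.8

(each reading ± 0.5 percentage points)

- the numbers in the tables scatter by 0.5 percentage points (one standard deviation)

- the flask that comes out highest in amount of E, in percent of the L charged, or "all alike" when all lie within 1.5 percentage points (elm / maple / oak / alder / all alike)
- E at the end, in percent of the L charged, elm
- E at the end, in percent of the L charged, maple
- E at the end, in percent of the L charged, oak
- E at the end, in percent of the L charged, alder

Turned round: "all alike" needs oak and alder within 1.5 percentage points of each other. Spring and midnight lie between those two temperatures, yet their readings at 2.00 h stand 5.5 points apart, with a scatter of 0.5 points on each reading. So that gap would have to belong to something other than temperature, and the other thing that differs is X, charged at 0.660 of L in spring and 0.420 in midnight. Counting turnovers, midnight's last reading comes to 0.102 E per X charged. Even if E went strictly with X, X covers a factor 1.57 of the reading ratio 2.83, so a rest stays for temperature. I assume the whole ratio is temperature and reckon: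

gain = R · ln(spring reading ÷ midnight reading) ÷ (difference of reciprocal temperatures) = 73.7 kJ mol⁻¹

alder = midnight's last reading, scaled by the gain = 17.6%

oak = the same, scaled down = 2.47%

This yield gain, the slope of ln E against reciprocal temperature at equal time (an apparent activation energy), is what I carry. It puts alder and oak ten times the margin apart, so I name alder.

The forecast also names alder, with elm 3.9%, maple 5.2%, oak 2.1% and alder 5.5%, reading “X driving the reaction while dying or being consumed”. My alder stands higher than its alder.

The flasks give alder highest: elm 6.58%, maple 13.6%, oak 1.93%, alder 16.8%.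

    L → E (k = 0.210 h⁻¹, Ea = 122 kJ mol⁻¹)
    2 L → Q (k = 13.0 L mol⁻¹ h⁻¹, Ea = 59.0 kJ mol⁻¹)
    L + Q → J (k = 0.970 L mol⁻¹ h⁻¹, Ea = 106 kJ mol⁻¹)
    L + X → G (k = 1.60 L mol⁻¹ h⁻¹, Ea = 78.0 kJ mol⁻¹)
    (constants at 110 °C)

Alder holds 16.8% where the gain gave 17.6%, and the gain carried to elm gives 6.86% where elm holds 6.58%. From oak to alder the step of L into E speeds up by a factor 26, and the step of two L into Q has an activation energy 63.0 kJ mol⁻¹ lower than that step's. In maple at 5.00 h, L passes into Q at 0.51 of the rate at which it passes into E.

(The earlier runs and the new flask were generated by integration with constants of no real substance; the scatter is artificial.)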